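**Assumptions**
- C-Prenylation of 2,4-dihydroxyacetophenone goes mainly at C3, between the two OH groups. The minor C5 isomer and the O-prenyl ether are removed by chromatography.
- The target SMILES is (2S)-7,4'-dihydroxy-8,3'-diprenylflavanone. I checked the CIP assignment of the stereocentre: O > aryl > CH2 > H gives S.

**Retrosynthesis**
1. Glabrol comes from acid removal of two MOM ethers from the (2S)-flavanone.
2. The pyranone ring (C2–O bond) is formed last, by a catalyst-controlled enantioselective intramolecular oxa-Michael addition of a 2'-hydroxychalcone. This is the only stereocentre.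
3. The chalcone C=C bond is made by Claisen–Schmidt condensation of 3-prenyl-2,4-dihydroxyacetophenone with 3-prenyl-4-hydroxybenzaldehyde.
4. Each prenylated arene comes from direct ortho C-prenylation of a commercial phenol with prenyl bromide.
5. Ring order: both aromatic rings are already present. The enone is formed in step 3 and the heterocycle in step 5.

---

**Step 1**
Reactants: 1 (2,4-dihydroxyacetophenone); 2 (prenyl bromide)
Product: 3 (1-[2,4-dihydroxy-3-(3-methylbut-2-enyl)phenyl]ethanone)
Conditions: 2 (1.0 equiv), KOH (2.2 equiv), MeOH/H2O, 0 °C → rt, 24 h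
Reagents that add atoms: prenyl bromide, CC(C)=CCBr
Why: Phenoxide ortho C-alkylation (Friedel–Crafts-type, favoured in protic media) goes mainly at the C3 position between the two OH groups. There is no stereocentre.

**Step 2**
Reactants: 4 (4-hydroxybenzaldehyde); 2 (prenyl bromide)
Product: 5 (4-hydroxy-3-(3-methylbut-2-enyl)benzaldehyde)
Conditions: 2 (1.0 equiv), NaOH (2.2 equiv), H2O/MeOH, 0 °C → rt, 24 h
Reagents that add atoms: prenyl bromide, CC(C)=CCBr
Why: The para position is blocked by CHO, so aqueous phenoxide C-alkylation occurs ortho to OH. The mono-C-prenyl product is separated from O-prenyl and di-prenyl by-products.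

**Step 3**
Reactants: 3; 5
Product: 6 ((E)-1-[2,4-dihydroxy-3-prenylphenyl]-3-[4-hydroxy-3-prenylphenyl]prop-2-en-1-one)
Conditions: 50% aq. KOH, EtOH, rt, 48 h; then 1 M HCl to pH 3
Reagents that add atoms: none
Why: Claisen–Schmidt (aldol/E1cB) condensation gives the thermodynamic E-chalcone. Excess base keeps the phenols as phenolates, so the chalcone does not cyclise. Acidification returns the free phenols.

**Step 4**
Reactants: 6; 7 (chloromethyl methyl ether, MOMCl)
Product: 8 ((E)-chalcone with 4-OMOM and 4'-OMOM, 2'-OH free)
Conditions: 7 (2.3 equiv), i-Pr2NEt, CH2Cl2, 0 °C → rt, 3 h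
Reagents that add atoms: MOMCl, COCCl
Why: The 2'-OH is locked in a strong hydrogen bond to the carbonyl and is unreactive to mild base/MOMCl, so only the 4-OH and 4'-OH are protected. Protecting them keeps the acidic phenols from quenching the basic catalyst in step 5. There is no stereocentre.

**Step 5**
Reactants: 8
Product: 9 ((2S)-7,4'-bis(MOM-oxy)-8,3'-diprenylflavanone)
Conditions: cat. cinchona-derived bifunctional thiourea (15 mol %), toluene, 25 °C, 3–5 d; recycle recovered 8
Reagents that add atoms: none
Why: This is an enantioselective intramolecular oxa-Michael (6-endo-trig) cyclisation. The catalyst's tertiary amine deprotonates the 2'-OH while the thiourea binds the enone carbonyl, so the phenoxide adds to one face of the enone. The C2 configuration is set here. I use the quinine- or quinidine-derived pseudo-enantiomer that gives 2S.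

**Step 6**
Reactants: 9
Product: 10 (glabrol, (2S)-7,4'-dihydroxy-8,3'-diprenylflavanone)
Conditions: 2 M HCl, THF/MeOH (1:1), 40 °C, 6 h
Reagents that add atoms: none
Why: Acid-mediated hydrolysis of the MOM acetals. Prenyl alkenes, the ketone and the benzylic C2–O stereocentre tolerate these mild conditions, and no base is present to cause ring-opening racemisation.

---

**Compound list**

| No. | Name | SMILES | Role |
|---|---|---|---|
| 1 | 2,4-Dihydroxyacetophenone | CC(=O)c1ccc(O)cc1O | starting material |
| 2 | Prenyl bromide (1-bromo-3-methylbut-2-ene) | CC(C)=CCBr | starting material |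
| 3 | 2,4-Dihydroxy-3-prenylacetophenone | CC(=O)c1ccc(O)c(CC=C(C)C)c1O | intermediate |
| 4 | 4-Hydroxybenzaldehyde | O=Cc1ccc(O)cc1 | starting material |
| 5 | 4-Hydroxy-3-prenylbenzaldehyde | O=Cc1ccc(O)c(CC=C(C)C)c1 | intermediate |
| 6 | (E)-2',4,4'-Trihydroxy-3,3'-diprenylchalcone | CC(C)=CCc1cc(/C=C/C(=O)c2ccc(O)c(CC=C(C)C)c2O)ccc1O | intermediate |
| 7 | Chloromethyl methyl ether (MOMCl) | COCCl | starting material (reagent) |
| 8 | (E)-4,4'-Bis(MOM-oxy)-2'-hydroxy-3,3'-diprenylchalcone | CC(C)=CCc1cc(/C=C/C(=O)c2ccc(OCOC)c(CC=C(C)C)c2O)ccc1OCOC | intermediate |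
| 9 | (2S)-7,4'-Bis(MOM-oxy)-8,3'-diprenylflavanone | CC(C)=CCc1cc([C@@H]2CC(=O)c3ccc(OCOC)c(CC=C(C)C)c3O2)ccc1OCOC | intermediate |
| 10 | Glabrol | CC(C)=CCc1cc([C@@H]2CC(=O)c3ccc(O)c(CC=C(C)C)c3O2)ccc1O | target |

---

**Totals**
- Total steps: 6.
- Longest linear sequence: 5 steps (1 → 3 → 6 → 8 → 9 → 10).

**Three steps most likely to fail**

1. **Steps 1 and 2 (direct C-prenylation).** Yields are modest, and O-alkylation, C5 alkylation and di-prenylation compete.
   - Fallback: directed ortho-metalation. Use 4-OMOM-2-hydroxyacetophenone (for 3) or MOM-protected 4-bromophenol (s-BuLi, prenyl bromide/CuI, then BuLi/DMF) for the aldehyde.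

2. **Step 5 (enantioselective oxa-Michael).** The enone is electron-rich, so conversion is slow. The ring closure is reversible, so ee can erode over time.
   - Fallback: chemoenzymatic cyclisation of the free-phenol chalcone 6 with chalcone isomerase at pH 7.5, which gives the 2S flavanone directly. Then prenyl-tolerant MOM protection is not needed, and only steps 1–3 precede it.
   - A second fallback is Pd-catalysed asymmetric conjugate arylation of a 7-OMOM-8-prenylchromone with the 4-OMOM-3-prenylphenylboronic acid.

3. **Step 3 (Claisen–Schmidt on free phenols).** Yields are low with polyphenolates, and racemic flavanone can form as a by-product.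
   - Fallback: protect the phenols first. Make the 4-OMOM acetophenone and the OMOM aldehyde, then condense them with Ba(OH)2/MeOH. This gives 8 directly and removes step 4.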